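Ring B of ferocaulidin is a cyclohexenone whose C6 carbonyl and C7=C8 alkene are the trace of a 2-silyloxydiene after cycloaddition and Saegusa–Ito oxidation. The route therefore rests on one disconnection, C5–C10 plus C8–C9, made in a single intramolecular Diels–Alder reaction that closes rings A and B, sets C5, C9 and C10 and leaves C6 as a silyl enol ether. Its precursor is an open-chain triene: a (Z)-silyl dienol ether (C5=C6–C7=C8) joined through C4–C1, carrying the gem-dimethyl group and an (R)-silyloxy stereocentre at C3, to an (E)-β-methyl enoate (C9=C10). C3 steers the facial sense and is inverted at the end, after umbelliferone is attached.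

Key step: step 11

Remarks. Ring atoms carry drimane numbers throughout, also in the open-chain compounds (C1–C10 in the decalin, C11 on C9, C12 on C8, C13 and C14 on C4, C15 on C10). In names, "drim" gives the constitution only; the configuration is fixed by the CIP descriptors and the SMILES. TBS = tert-butyldimethylsilyl. Assumption: the equatorial preference of the C3 silyloxy group in the chair-folded tether is taken to be large enough for a useful facial bias in step 11.

Step 1
Reactants: 1 2-(2-bromoethyl)-2-methyl-1,3-dioxolane; 2 2,2-dimethylpent-4-enal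
Product: 4 racemic 4,4-dimethyl-1-(2-methyl-1,3-dioxolan-2-yl)hept-6-en-3-ol, via Grignard reagent 3 (not isolated)
Conditions: Mg (I2-activated), THF, 25–30 °C; then 2, 0 °C; aqueous work-up
Reagents that add atoms: none
Why: Grignard addition to a non-enolizable aldehyde, in which the ketal-bearing organomagnesium reagent is stable in THF near room temperature and the new carbinol centre (C3) forms as a racemate that steps 2 and 3 replace by one configuration.

Step 2
Reactants: 4 racemic 4,4-dimethyl-1-(2-methyl-1,3-dioxolan-2-yl)hept-6-en-3-ol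
Product: 5 4,4-dimethyl-1-(2-methyl-1,3-dioxolan-2-yl)hept-6-en-3-one
Conditions: (n-Pr4N)RuO4 (5 mol%), NMO (1.5 equiv), 4 Å MS, CH2Cl2, rt
Reagents that add atoms: none
Why: Ley–Griffith oxidation of a secondary alcohol to the ketone under neutral conditions that spare the dioxolane and the terminal alkene, erasing the racemic centre.

Step 3
Reactants: 5 4,4-dimethyl-1-(2-methyl-1,3-dioxolan-2-yl)hept-6-en-3-one
Product: 6 (3R)-4,4-dimethyl-1-(2-methyl-1,3-dioxolan-2-yl)hept-6-en-3-ol
Conditions: (S)-2-methyl-CBS-oxazaborolidine (0.2 equiv), catecholborane (1.8 equiv), toluene, −40 → 0 °C; MeOH, then aqueous work-up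
Reagents that add atoms: none
Why: Corey–Bakshi–Shibata reduction in which the quaternary C4 flank acts as the large group and the CH2 chain as the small one, so that the (S)-catalyst should deliver hydride to the face giving the (R)-carbinol, with catecholborane as hydride source because it does not hydroborate the terminal alkene at this temperature.

Step 4
Reactants: 6 (3R)-4,4-dimethyl-1-(2-methyl-1,3-dioxolan-2-yl)hept-6-en-3-ol
Product: 7 tert-butyl{[(3R)-4,4-dimethyl-1-(2-methyl-1,3-dioxolan-2-yl)hept-6-en-3-yl]oxy}dimethylsilane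
Conditions: TBSOTf (1.2 equiv), 2,6-lutidine (2 equiv), CH2Cl2, −78 → 0 °C
Reagents that add atoms: tert-butyldimethylsilyl trifluoromethanesulfonate, CC(C)(C)[Si](C)(C)OS(=O)(=O)C(F)(F)F
Why: Silyl ether formation with the silyl triflate, which a secondary alcohol next to a quaternary carbon requires, under buffered low-temperature conditions that leave the dioxolane closed and C3 untouched.

Step 5
Reactants: 7 tert-butyl{[(3R)-4,4-dimethyl-1-(2-methyl-1,3-dioxolan-2-yl)hept-6-en-3-yl]oxy}dimethylsilane
Product: 8 (5R)-5-[(tert-butyldimethylsilyl)oxy]-6,6-dimethylnon-8-en-2-one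
Conditions: PPTS (0.2 equiv), acetone–H2O (10:1), 55 °C
Reagents that add atoms: water, O
Why: Acid-catalysed ketal hydrolysis unveils the methyl ketone, while the hindered secondary silyl ether and the alkene are stable to the weakly acidic pyridinium salt.

Step 6
Reactants: 8 (5R)-5-[(tert-butyldimethylsilyl)oxy]-6,6-dimethylnon-8-en-2-one; 9 trimethyl phosphonoacetate
Product: 11 methyl (2E,6R)-6-[(tert-butyldimethylsilyl)oxy]-3,7,7-trimethyldeca-2,9-dienoate, via sodium phosphonate carbanion 10 (not isolated)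
Conditions: NaH, THF, 0 °C; then 8, rt → 50 °C; chromatography to remove the minor (2Z)-isomer
Reagents that add atoms: none
Why: Horner–Wadsworth–Emmons olefination of the methyl ketone, in which reversible addition and the longer CH2 chain trans to the ester should favour the (2E)-enoate, the minor (2Z)-isomer being removed because this geometry later fixes C9 against C10.

Step 7
Reactants: 11 methyl (2E,6R)-6-[(tert-butyldimethylsilyl)oxy]-3,7,7-trimethyldeca-2,9-dienoate
Product: 12 methyl (2E,6R)-6-[(tert-butyldimethylsilyl)oxy]-3,7,7-trimethyl-9-oxodec-2-enoate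
Conditions: PdCl2 (10 mol%), CuCl (20 mol%), O2 (1 atm), DMF–H2O (7:1), rt
Reagents that add atoms: water, O
Why: Tsuji–Wacker oxidation, in which Markovnikov hydroxypalladation of the monosubstituted alkene by divalent palladium gives the methyl ketone and the electron-poor trisubstituted enoate does not compete.

Step 8
Reactants: 12 methyl (2E,6R)-6-[(tert-butyldimethylsilyl)oxy]-3,7,7-trimethyl-9-oxodec-2-enoate; 13 acetaldehyde
Product: 15 methyl (2E,6R)-6-[(tert-butyldimethylsilyl)oxy]-11-hydroxy-3,7,7-trimethyl-9-oxododec-2-enoate (C11 epimers), via dibutylboron enolate 14 (not isolated)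
Conditions: Bu2BOTf (1.2 equiv), iPr2NEt (1.4 equiv), CH2Cl2, −78 °C; then CH3CHO (3 equiv), −78 → −20 °C; MeOH, pH 7 buffer, H2O2, 0 °C
Reagents that add atoms: none
Why: Boron-mediated aldol addition in which Bu2BOTf and the hindered amine enolize only the ketone, on its methyl side and not at the neopentyl C5 methylene, so that the enoate never meets a strong base, and the new carbinol centre is of no consequence because step 9 removes it.

Step 9
Reactants: 15 methyl (2E,6R)-6-[(tert-butyldimethylsilyl)oxy]-11-hydroxy-3,7,7-trimethyl-9-oxododec-2-enoate (C11 epimers)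
Product: 17 methyl (2E,6R,10E)-6-[(tert-butyldimethylsilyl)oxy]-3,7,7-trimethyl-9-oxododeca-2,10-dienoate, via mesylate 16 (not isolated)
Conditions: MsCl, Et3N, CH2Cl2, 0 °C; then DBU, rt
Reagents that add atoms: none
Why: Mesylation followed by base-induced β-elimination (E1cB) of the β-sulfonyloxy ketone gives the conjugated enone, for which the (E)-geometry is the thermodynamic one.

Step 10
Reactants: 17 methyl (2E,6R,10E)-6-[(tert-butyldimethylsilyl)oxy]-3,7,7-trimethyl-9-oxododeca-2,10-dienoate
Product: 18 methyl (2E,6R,8Z,10E)-6,9-bis[(tert-butyldimethylsilyl)oxy]-3,7,7-trimethyldodeca-2,8,10-trienoate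
Conditions: TBSOTf (1.3 equiv), Et3N (2 equiv), CH2Cl2, −78 → 0 °C; cold NaHCO3 work-up, Et3N-deactivated silica
Reagents that add atoms: tert-butyldimethylsilyl trifluoromethanesulfonate, CC(C)(C)[Si](C)(C)OS(=O)(=O)C(F)(F)F
Why: Soft enolization, in which O-silylation of the enone and deprotonation at the α′-carbon C5 by the amine give the cross-conjugated 2-silyloxydiene with (Z)-geometry at C5=C6, because the alternative would press the quaternary C4 against the propenyl group (allylic strain), while the ester is inert to this mild base.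

Step 11
Reactants: 18 methyl (2E,6R,8Z,10E)-6,9-bis[(tert-butyldimethylsilyl)oxy]-3,7,7-trimethyldodeca-2,8,10-trienoate
Product: 19 methyl (3R,5S,8R,9R,10R)-3,6-bis[(tert-butyldimethylsilyl)oxy]drim-6-en-11-oate (H5 trans to the C10 methyl; C9 ester and C8 methyl cis to the C10 methyl; C3 silyloxy equatorial)
Conditions: degassed toluene (0.01 M), BHT (cat.), silylated glassware, sealed tube, 180 °C
Reagents that add atoms: none
Why: Thermal, concerted and suprafacial [4+2] cycloaddition of normal electron demand between the electron-rich (Z)-2-silyloxydiene C5=C6–C7=C8 and the enoate C9=C10, the closest known reaction type being the intramolecular Diels–Alder reaction of 1,7,9-decatrienoates with the tether on the diene terminus. Ring B closes as the cyclohexene of the cycloaddition (C5–C10 and C8–C9 made together), and ring A closes in the fused mode because the four-carbon tether C1–C4 links C10 to C5 and folds as a chair. C9 and C10 take their cis ester/methyl relation from the (E)-enoate, C5 and C8 take H5 and H8 cis from the (Z)-enol ether and (E)-propenyl geometries, and the ester-endo (tether-anti) transition state joins the two sets so that H5 is trans to the C10 methyl and the provisional C8 methyl is cis to the ester. The absolute sense of C5, C9 and C10 is relayed from the (R)-C3 centre of step 3, whose silyloxy group prefers the equatorial site of the chair tether. The step needs endo and π-facial selectivity: the first is secured by the (E)-enoate placing its ester under the diene while the tether stays anti, the second by the equatorial preference of the bulky C3 silyloxy group, and the gem-dimethyl group at C4 favours the reactive fold. Adducts of the wrong face or of the exo mode are diastereomers of 19 and would be separated here, before C3 is turned into a ketone.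

Step 12
Reactants: 19 methyl (3R,5S,8R,9R,10R)-3,6-bis[(tert-butyldimethylsilyl)oxy]drim-6-en-11-oate
Product: 20 (3R,5S,8S,9R,10S)-3,6-bis[(tert-butyldimethylsilyl)oxy]drim-6-en-11-ol
Conditions: LiAlH4 (1.5 equiv), Et2O, 0 °C; Na2SO4·10H2O quench
Reagents that add atoms: none
Why: Hydride reduction of the ester to the primary C11 alcohol, during which the silyl enol ether keeps the C6 carbonyl masked, no stereocentre is touched and the work-up stays non-acidic.

Step 13
Reactants: 20 (3R,5S,8S,9R,10S)-3,6-bis[(tert-butyldimethylsilyl)oxy]drim-6-en-11-ol; 21 umbelliferone (7-hydroxy-2H-chromen-2-one)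
Product: 22 7-{[(3R,5S,8S,9R,10S)-3,6-bis[(tert-butyldimethylsilyl)oxy]drim-6-en-11-yl]oxy}-2H-chromen-2-one
Conditions: PPh3, DIAD, THF, 0 °C → rt
Reagents that add atoms: none
Why: Mitsunobu etherification in which the acidic phenol displaces the activated primary C11 oxygen in an SN2 step (no stereocentre involved), run while C6 is still an enol ether so that H9 is not acidic and elimination across C9–C11 cannot compete.

Step 14
Reactants: 22 7-{[(3R,5S,8S,9R,10S)-3,6-bis[(tert-butyldimethylsilyl)oxy]drim-6-en-11-yl]oxy}-2H-chromen-2-one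
Product: 23 7-{[(3R,5S,9R,10S)-3-[(tert-butyldimethylsilyl)oxy]-6-oxodrim-7-en-11-yl]oxy}-2H-chromen-2-one
Conditions: Pd(OAc)2 (1.1 equiv), MeCN, 40 °C
Reagents that add atoms: none
Why: Saegusa–Ito oxidation, in which the silyl enol ether hands C7 to divalent palladium and syn β-hydride elimination of H8 gives the C7=C8 enone, the only possible outcome since neither C4 nor C10 carries a hydrogen next to C5, and the provisional C8 centre disappears.

Step 15
Reactants: 23 7-{[(3R,5S,9R,10S)-3-[(tert-butyldimethylsilyl)oxy]-6-oxodrim-7-en-11-yl]oxy}-2H-chromen-2-one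
Product: 24 7-{[(3R,5S,9R,10S)-3-hydroxy-6-oxodrim-7-en-11-yl]oxy}-2H-chromen-2-one (3-epi-ferocaulidin, equatorial alcohol)
Conditions: HF (48% aq), MeCN, rt
Reagents that add atoms: none
Why: Acidic fluoride cleavage of the hindered secondary silyl ether, chosen over basic fluoride because a base could deprotonate C9 (γ to the enone) and expel the aryloxy group from C11.

Step 16
Reactants: 24 7-{[(3R,5S,9R,10S)-3-hydroxy-6-oxodrim-7-en-11-yl]oxy}-2H-chromen-2-one
Product: 25 7-{[(5S,9R,10S)-3,6-dioxodrim-7-en-11-yl]oxy}-2H-chromen-2-one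
Conditions: Dess–Martin periodinane, CH2Cl2, rt
Reagents that add atoms: none
Why: Dess–Martin oxidation of the equatorial C3 alcohol to the ketone under nearly neutral conditions that leave the enone, the aryl ether and the coumarin alone, removing the C3 centre on purpose.

Step 17
Reactants: 25 7-{[(5S,9R,10S)-3,6-dioxodrim-7-en-11-yl]oxy}-2H-chromen-2-one
Product: 26 ferocaulidin, 7-{[(3S,5S,9R,10S)-3-hydroxy-6-oxodrim-7-en-11-yl]oxy}-2H-chromen-2-one
Conditions: LiBH(s-Bu)3 (1.1 equiv), THF, −78 °C; AcOH quench at −78 °C, no oxidative work-up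
Reagents that add atoms: none
Why: Diastereoselective ketone reduction with a bulky trialkylborohydride, which attacks 4,4-dimethyl-3-oxodecalins along the equatorial trajectory and so should give the axial (3S)-alcohol, the saturated ketone being expected to react at −78 °C well ahead of the hindered β,β-disubstituted C6 enone and the electron-rich coumarin lactone.

Compound list
1 | 2-(2-bromoethyl)-2-methyl-1,3-dioxolane | CC1(CCBr)OCCO1 | starting material
2 | 2,2-dimethylpent-4-enal | C=CCC(C)(C)C=O | starting material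
3 | [2-(2-methyl-1,3-dioxolan-2-yl)ethyl]magnesium bromide (formed in the flask) | CC1(CC[Mg]Br)OCCO1 | intermediate
4 | racemic 4,4-dimethyl-1-(2-methyl-1,3-dioxolan-2-yl)hept-6-en-3-ol | CC1(CCC(O)C(C)(C)CC=C)OCCO1 | intermediate
5 | 4,4-dimethyl-1-(2-methyl-1,3-dioxolan-2-yl)hept-6-en-3-one | CC1(CCC(=O)C(C)(C)CC=C)OCCO1 | intermediate
6 | (3R)-4,4-dimethyl-1-(2-methyl-1,3-dioxolan-2-yl)hept-6-en-3-ol | C=CCC(C)(C)[C@H](O)CCC1(C)OCCO1 | intermediate
7 | tert-butyl{[(3R)-4,4-dimethyl-1-(2-methyl-1,3-dioxolan-2-yl)hept-6-en-3-yl]oxy}dimethylsilane | C=CCC(C)(C)[C@H](O[Si](C)(C)C(C)(C)C)CCC1(C)OCCO1 | intermediate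
8 | (5R)-5-[(tert-butyldimethylsilyl)oxy]-6,6-dimethylnon-8-en-2-one | C=CCC(C)(C)[C@H](O[Si](C)(C)C(C)(C)C)CCC(C)=O | intermediate
9 | trimethyl phosphonoacetate | COC(=O)CP(=O)(OC)OC | starting material
10 | sodium salt of the trimethyl phosphonoacetate carbanion (formed in the flask) | [Na+].COC(=O)[CH-]P(=O)(OC)OC | intermediate
11 | methyl (2E,6R)-6-[(tert-butyldimethylsilyl)oxy]-3,7,7-trimethyldeca-2,9-dienoate | C=CCC(C)(C)[C@H](O[Si](C)(C)C(C)(C)C)CC/C(C)=C/C(=O)OC | intermediate
12 | methyl (2E,6R)-6-[(tert-butyldimethylsilyl)oxy]-3,7,7-trimethyl-9-oxodec-2-enoate | CC(=O)CC(C)(C)[C@H](O[Si](C)(C)C(C)(C)C)CC/C(C)=C/C(=O)OC | intermediate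
13 | acetaldehyde | CC=O | starting material
14 | dibutylboron enolate of 12 on the methyl side (formed in the flask) | C=C(OB(CCCC)CCCC)CC(C)(C)[C@H](O[Si](C)(C)C(C)(C)C)CC/C(C)=C/C(=O)OC | intermediate
15 | methyl (2E,6R)-6-[(tert-butyldimethylsilyl)oxy]-11-hydroxy-3,7,7-trimethyl-9-oxododec-2-enoate (C11 epimers) | CC(O)CC(=O)CC(C)(C)[C@H](O[Si](C)(C)C(C)(C)C)CC/C(C)=C/C(=O)OC | intermediate
16 | methyl (2E,6R)-6-[(tert-butyldimethylsilyl)oxy]-11-[(methylsulfonyl)oxy]-3,7,7-trimethyl-9-oxododec-2-enoate (formed in the flask) | CC(OS(C)(=O)=O)CC(=O)CC(C)(C)[C@H](O[Si](C)(C)C(C)(C)C)CC/C(C)=C/C(=O)OC | intermediate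
17 | methyl (2E,6R,10E)-6-[(tert-butyldimethylsilyl)oxy]-3,7,7-trimethyl-9-oxododeca-2,10-dienoate | C/C=C/C(=O)CC(C)(C)[C@H](O[Si](C)(C)C(C)(C)C)CC/C(C)=C/C(=O)OC | intermediate
18 | methyl (2E,6R,8Z,10E)-6,9-bis[(tert-butyldimethylsilyl)oxy]-3,7,7-trimethyldodeca-2,8,10-trienoate | C/C=C/C(O[Si](C)(C)C(C)(C)C)=C/C(C)(C)[C@H](O[Si](C)(C)C(C)(C)C)CC/C(C)=C/C(=O)OC | intermediate
19 | methyl (3R,5S,8R,9R,10R)-3,6-bis[(tert-butyldimethylsilyl)oxy]drim-6-en-11-oate | C[C@@H]1C=C(O[Si](C)(C)C(C)(C)C)[C@@H]2C(C)(C)[C@H](O[Si](C)(C)C(C)(C)C)CC[C@@]2(C)[C@@H]1C(=O)OC | intermediate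
20 | (3R,5S,8S,9R,10S)-3,6-bis[(tert-butyldimethylsilyl)oxy]drim-6-en-11-ol | C[C@@H]1C=C(O[Si](C)(C)C(C)(C)C)[C@@H]2C(C)(C)[C@H](O[Si](C)(C)C(C)(C)C)CC[C@@]2(C)[C@@H]1CO | intermediate
21 | umbelliferone (7-hydroxy-2H-chromen-2-one) | O=c1ccc2ccc(O)cc2o1 | starting material
22 | 7-{[(3R,5S,8S,9R,10S)-3,6-bis[(tert-butyldimethylsilyl)oxy]drim-6-en-11-yl]oxy}-2H-chromen-2-one | C[C@@H]1C=C(O[Si](C)(C)C(C)(C)C)[C@@H]2C(C)(C)[C@H](O[Si](C)(C)C(C)(C)C)CC[C@@]2(C)[C@@H]1COc1ccc2ccc(=O)oc2c1 | intermediate
23 | 7-{[(3R,5S,9R,10S)-3-[(tert-butyldimethylsilyl)oxy]-6-oxodrim-7-en-11-yl]oxy}-2H-chromen-2-one | CC1=CC(=O)[C@@H]2C(C)(C)[C@H](O[Si](C)(C)C(C)(C)C)CC[C@@]2(C)[C@@H]1COc1ccc2ccc(=O)oc2c1 | intermediate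
24 | 7-{[(3R,5S,9R,10S)-3-hydroxy-6-oxodrim-7-en-11-yl]oxy}-2H-chromen-2-one (3-epi-ferocaulidin) | CC1=CC(=O)[C@@H]2C(C)(C)[C@H](O)CC[C@@]2(C)[C@@H]1COc1ccc2ccc(=O)oc2c1 | intermediate
25 | 7-{[(5S,9R,10S)-3,6-dioxodrim-7-en-11-yl]oxy}-2H-chromen-2-one | CC1=CC(=O)[C@@H]2C(C)(C)C(=O)CC[C@@]2(C)[C@@H]1COc1ccc2ccc(=O)oc2c1 | intermediate
26 | ferocaulidin, 7-{[(3S,5S,9R,10S)-3-hydroxy-6-oxodrim-7-en-11-yl]oxy}-2H-chromen-2-one | CC1=CC(=O)[C@@H]2C(C)(C)[C@@H](O)CC[C@@]2(C)[C@@H]1COc1ccc2ccc(=O)oc2c1 | target

Total step count: 17. Longest linear sequence: 17 steps (from 1 and 2 to 26); 9, 13 and 21 enter as purchased.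

Steps most likely to fail

Step 11. The cycloaddition may be too slow at the crowded C5–C10 bond, so that thermal decay or hydrolysis of the silyl dienol ether wins, or endo and facial discrimination may be weak. The fallback makes the same two bonds ionically and sets out from enone 17. LiN(SiMe3)2 in THF (−78 °C → rt) forms the cross-conjugated lithium dienolate, whose C5 adds to C10 of the enoate; the ester enolate so formed closes on C8 of the enone (intramolecular double Michael addition). Protonation should give methyl (3R,5S,8R,9R,10R)-3-[(tert-butyldimethylsilyl)oxy]-6-oxodriman-11-oate F1; its C8 epimer serves equally, since step 14 erases C8. Silylation with TBSOTf and Et3N, which enolizes toward the accessible C7 methylene and not toward the hindered ring-fusion C5–H, brings the route back at 19.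

Step 17. Chemoselectivity may be lost, with hydride going to the coumarin lactone or to the C6 carbonyl besides C3. The fallback inverts C3 before the coumarin is present and sets out from 19. Saegusa–Ito oxidation (Pd(OAc)2, MeCN) gives methyl (3R,5S,9R,10R)-3-[(tert-butyldimethylsilyl)oxy]-6-oxodrim-7-en-11-oate F2. HF in MeCN gives methyl (3R,5S,9R,10R)-3-hydroxy-6-oxodrim-7-en-11-oate F3, and Dess–Martin periodinane gives methyl (5S,9R,10R)-3,6-dioxodrim-7-en-11-oate F4. LiBH(s-Bu)3 at −78 °C reduces only the C3 ketone to the axial alcohol methyl (3S,5S,9R,10R)-3-hydroxy-6-oxodrim-7-en-11-oate F5. LiAlH4 then reduces ester and enone to (3S,5S,9R,10S)-drim-7-ene-3,6,11-triol F6 (C6 epimers). Mitsunobu coupling with 21 at the only primary hydroxyl gives 7-{[(3S,5S,9R,10S)-3,6-dihydroxydrim-7-en-11-yl]oxy}-2H-chromen-2-one F7. MnO2 re-oxidizes the allylic C6 alcohol alone, and the route is back at 26.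

Step 13. Substitution at the β-branched C11 may be slow, and elimination of the activated alcohol may compete. The fallback forms the aryl–oxygen bond in place of the alkyl–oxygen bond and sets out from 20. Palladium-catalysed C–O cross-coupling with purchased 7-bromocoumarin (SMILES O=c1ccc2ccc(Br)cc2o1; [Pd(allyl)Cl]2, RockPhos, Cs2CO3, toluene, 90 °C, zerovalent palladium as the active species) should give the same ether, so the route is back at 22. No compound outside the list is made on this way (entry F0).

Further compounds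
F1 | step 11 | methyl (3R,5S,8R,9R,10R)-3-[(tert-butyldimethylsilyl)oxy]-6-oxodriman-11-oate | C[C@@H]1CC(=O)[C@@H]2C(C)(C)[C@H](O[Si](C)(C)C(C)(C)C)CC[C@@]2(C)[C@@H]1C(=O)OC
F2 | step 17 | methyl (3R,5S,9R,10R)-3-[(tert-butyldimethylsilyl)oxy]-6-oxodrim-7-en-11-oate | CC1=CC(=O)[C@@H]2C(C)(C)[C@H](O[Si](C)(C)C(C)(C)C)CC[C@@]2(C)[C@@H]1C(=O)OC
F3 | step 17 | methyl (3R,5S,9R,10R)-3-hydroxy-6-oxodrim-7-en-11-oate | CC1=CC(=O)[C@@H]2C(C)(C)[C@H](O)CC[C@@]2(C)[C@@H]1C(=O)OC
F4 | step 17 | methyl (5S,9R,10R)-3,6-dioxodrim-7-en-11-oate | CC1=CC(=O)[C@@H]2C(C)(C)C(=O)CC[C@@]2(C)[C@@H]1C(=O)OC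
F5 | step 17 | methyl (3S,5S,9R,10R)-3-hydroxy-6-oxodrim-7-en-11-oate | CC1=CC(=O)[C@@H]2C(C)(C)[C@@H](O)CC[C@@]2(C)[C@@H]1C(=O)OC
F6 | step 17 | (3S,5S,9R,10S)-drim-7-ene-3,6,11-triol (C6 epimers) | CC1=CC(O)[C@@H]2C(C)(C)[C@@H](O)CC[C@@]2(C)[C@@H]1CO
F7 | step 17 | 7-{[(3S,5S,9R,10S)-3,6-dihydroxydrim-7-en-11-yl]oxy}-2H-chromen-2-one (C6 epimers) | CC1=CC(O)[C@@H]2C(C)(C)[C@@H](O)CC[C@@]2(C)[C@@H]1COc1ccc2ccc(=O)oc2c1
F0 | step 13 | none | none
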